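The ratio [target]/[isomer of the product] at rest is 2.44 at 20 °C, and the question here is how close each flask comes, within its time, to the ratio at rest for its own temperature.

all flasks: starting material 0.0010 M; protic impurity 0.0500 mM; free enzyme 0.0023 mol%; stray impurity 0.033 µM; time 30 s

| charge | temperature | remark |
|---|---|---|
| beta | 20 °C |  |
| epsilon | −40 °C |  |
| alpha |  | at −40 °C until 10 s, from then on at 20 °C |
| gamma | −10 °C |  |

- the flask that comes out highest in share of target in all that became target or isomer of the product, or "all alike" when all lie within 1.5 percentage points (beta / epsilon / alpha / gamma / all alike)
- share of target in all that became target or isomer of the product, beta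
- share of target in all that became target or isomer of the product, epsilon
- share of target in all that became target or isomer of the product, alpha
- share of target in all that became target or isomer of the product, gamma

- the list of constants is for 20 °C, to be carried to other temperatures by the activation energies and enthalpies

    free enzyme → unfolded enzyme (k1 = 5.5 × 10⁻⁴ s⁻¹, Ea1 = 181 kJ mol⁻¹)
    starting material + free enzyme ⇌ complex (K2 = 1500 M⁻¹, k2 = 2.5 × 10⁸ M⁻¹ s⁻¹, Ea2 = 12.0 kJ mol⁻¹, ΔH2 = −26.0 kJ mol⁻¹)
    complex → free enzyme + target (k3 = 20000 s⁻¹, Ea3 = 40.0 kJ mol⁻¹)
    target ⇌ isomer of the product (K4 = 0.41, k4 = 0.11 s⁻¹, Ea4 = 84.0 kJ mol⁻¹, ΔH4 = −44.0 kJ mol⁻¹)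
    free enzyme + stray impurity → spent catalyst (k5 = 5.0 × 10⁷ M⁻¹ s⁻¹, Ea5 = 17.0 kJ mol⁻¹)
    starting material + protic impurity → quenched substrate (k6 = 1500 M⁻¹ s⁻¹, Ea6 = 41.0 kJ mol⁻¹)
    (constants at 20 °C)

I build the flask by hand, one process at a time. With turnover by itself, starting material binds free enzyme, the complex releases target, and the share stands at 100 percent however fast this runs.

Now I add step 4. The equilibrium share of target is 70.9% at 20 °C, and the inverse of the sum of forward and backward constants gives 2.64 s. This relaxation time, the time in which the excess of the share over equilibrium shrinks by a factor e, is what I carry. Product made evenly over a stretch of time at one temperature keeps an average excess of about the full excess times relaxation time over stretch, and production that slows down keeps less. Since the time of beta far exceeds its relaxation time, beta is under thermodynamic control and lies below 73.5%. Alpha's warm stretch of 20.0 s also far exceeds the relaxation time, so alpha lies below 74.8%, the product of its cold start being older still.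

Then comes the rest. The stray impurity, at 0.033 µM, outnumbers the free enzyme, at 0.0230 µM, so it can stop the turnover. Together with unfolding and the protic impurity it alters how much product forms, but none of these steps touches target or isomer. They enter the share through the age of the product, and a falling production is what my bound assumes.

Cold moves both halves of the reckoning. At −10 °C, in gamma, the equilibrium constant of step 4 becomes 3.21, so the equilibrium share drops to 23.8%. But the forward constant is 0.00216 s⁻¹, and the relaxation time grows to 352 s. Because the time of gamma is far shorter than that, gamma is under kinetic control. Its product can be no older than the flask, so gamma stays above 93.7%. At −40 °C, in epsilon, the forward constant is 1.55 × 10⁻⁵ s⁻¹, and the same floor gives >99.9%. My ranking therefore puts epsilon first.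

The forecast also names epsilon, with 70.9% for beta, >99.9% for epsilon, 71% for alpha and 94.8% for gamma. It holds that the warm flasks sit at the equilibrium share “whatever the enzyme and its poison do”. For gamma it takes product aged about 25 s, which gives a point above my floor.

The simulation gives 70.9% for beta, >99.9% for epsilon, 71.0% for alpha and 95.4% for gamma, so epsilon stands highest, and beta reads 100% with step 4 struck out. A longer wait moves gamma off the forecast's figure: at 300 s, a time of the order of its relaxation time 352 s, gamma holds a share of 57.3%. The neighbour like alpha with 0.0092 mol% of free enzyme has the same warm stretch of 7.57 relaxation times, and though it makes more target than alpha, 68.6% of the starting material charged, it reads 70.9%.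

All constants are those of an exercise.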